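**Retrosynthetic overview**
1. The target comes from its 2-O-TBS ether 26. The ten-membered ring of 26 is closed at C7–C8. The β-carbon (C7) of a 6R 3-(bromomethyl)butenolide is turned into a donor through its allylchromium, a homoenolate-type d3 synthon, and adds to the C8 aldehyde. This sets C7 and C8 and unveils the α-methylene lactone.
2. Ring order: the five-membered lactone is made first, by RCM of a 2-(bromomethyl)acrylate on a C6 vinyl carbinol. The ten-membered carbocycle is made second.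
3. C8 enters as 2-lithio-1,3-dithiane (a formyl anion) on a Z-Weinreb amide. A CBS reduction sets C9, and the angelate is installed before cyclisation.
4. C1–C6, C9, C10, C14 and C15 come from geranyl acetate, which supplies the E-C4=C5 alkene. D-Proline aminoxylation sets C2, and Still–Gennari olefination gives the Z-C1=C10 alkene.

Assumption: positions are given in germacrane numbering (C1–C15, lactone C6–O–C12). All numbered starting materials, (−)-MIB and the CBS catalyst are purchased.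

**Step 1**
Reactants: 1 geranyl acetate
Product: 2 (2E)-3-methyl-6-oxohex-2-en-1-yl acetate
Conditions: O3 (1.0 equiv), CH2Cl2–pyridine, −78 °C; then Me2S, −78 → 23 °C
Reagents that add atoms: ozone [O-][O+]=O
Why: Chemoselective ozonolysis works because the remote trisubstituted alkene is much more electron-rich than the one deactivated by the allylic acetate, so only it is cleaved and the E-alkene (future C4=C5) is kept.

**Step 2**
Reactants: 2 (2E)-3-methyl-6-oxohex-2-en-1-yl acetate; 3 nitrosobenzene; 4 ethyl 2-[bis(2,2,2-trifluoroethoxy)phosphoryl]propanoate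
Product: 6 ethyl (2Z,4S,6E)-8-acetoxy-2,6-dimethyl-4-[(phenylamino)oxy]octa-2,6-dienoate, via aminoxy aldehyde 5 (not isolated)
Conditions: 3 (0.9 equiv), D-proline (20 mol %), MeCN, −20 °C, 24 h; then cannulated into 4 (2.2 equiv), KN(SiMe3)2 (2.1 equiv), 18-crown-6, THF, −78 °C
Reagents that add atoms: nitrosobenzene O=Nc1ccccc1; ethyl 2-[bis(2,2,2-trifluoroethoxy)phosphoryl]propanoate CCOC(=O)C(C)P(=O)(OCC(F)(F)F)OCC(F)(F)F
Why: Proline-catalysed enamine α-aminoxylation with D-proline gives the S centre at C2, and the labile aldehyde is trapped at once by a Still–Gennari olefination whose kinetic elimination gives the Z-trisubstituted enoate (future C1=C10).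

**Step 3**
Reactants: 6 ethyl (2Z,4S,6E)-8-acetoxy-2,6-dimethyl-4-[(phenylamino)oxy]octa-2,6-dienoate
Product: 8 (2E)-3-methyl-4-[(2S)-4-methyl-5-oxo-2,5-dihydrofuran-2-yl]but-2-en-1-yl acetate, via hydroxy ester 7 (not isolated)
Conditions: Cu(OAc)2 (30 mol %), EtOH, 23 °C; then PPTS (10 mol %), toluene, 40 °C
Reagents that add atoms: none
Why: Cu(OAc)2-catalysed N–O cleavage frees the C2 hydroxyl, which lies cis to the ester and lactonises, so the butenolide locks the Z-geometry, removes any E-isomer, and leaves C2 untouched.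

**Step 4**
Reactants: 8 (2E)-3-methyl-4-[(2S)-4-methyl-5-oxo-2,5-dihydrofuran-2-yl]but-2-en-1-yl acetate; 9 N,O-dimethylhydroxylamine hydrochloride
Product: 10 (2Z,4S,6E)-4,8-dihydroxy-N-methoxy-N,2,6-trimethylocta-2,6-dienamide
Conditions: 9 (6 equiv), AlMe3 (6 equiv), CH2Cl2, 0 → 23 °C; aq. potassium sodium tartrate
Reagents that add atoms: N,O-dimethylhydroxylamine hydrochloride CNOC.Cl
Why: Weinreb aminolysis with the weakly basic aluminium amide opens the lactone as its aluminium alkoxide without γ-deprotonation (so C2 does not racemise), and the excess reagent removes the acetate in the same operation.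

**Step 5**
Reactants: 10 (2Z,4S,6E)-4,8-dihydroxy-N-methoxy-N,2,6-trimethylocta-2,6-dienamide
Product: 12 (2Z,4S,6E)-4-[(tert-butyldimethylsilyl)oxy]-N-methoxy-N,2,6-trimethyl-8-[(triethylsilyl)oxy]octa-2,6-dienamide, via mono-TES ether 11 (not isolated)
Conditions: TESCl (1.05 equiv), imidazole, CH2Cl2, −40 °C; then TBSOTf (1.3 equiv), 2,6-lutidine, −40 → 0 °C
Reagents that add atoms: chlorotriethylsilane CC[Si](Cl)(CC)CC; tert-butyldimethylsilyl triflate CC(C)(C)[Si](C)(C)OS(=O)(=O)C(F)(F)F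
Why: In this rate-differentiated silylation the primary allylic alcohol takes TES at low temperature, and the secondary C2 alcohol is then capped with the stronger silylating agent before it can relactonise.

**Step 6**
Reactants: 12 (2Z,4S,6E)-4-[(tert-butyldimethylsilyl)oxy]-N-methoxy-N,2,6-trimethyl-8-[(triethylsilyl)oxy]octa-2,6-dienamide; 13 1,3-dithiane
Product: 14 (2Z,4S,6E)-4-[(tert-butyldimethylsilyl)oxy]-1-(1,3-dithian-2-yl)-2,6-dimethyl-8-[(triethylsilyl)oxy]octa-2,6-dien-1-one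
Conditions: 13 (2.5 equiv), n-BuLi (2.4 equiv), THF, −30 °C; then 12, −78 → −30 °C; aq. NH4Cl
Reagents that add atoms: 1,3-dithiane C1CSCSC1
Why: In this Corey–Seebach acylation the formyl-anion equivalent adds only once to the Weinreb amide, because the chelated adduct is stable and the acyl dithiane is then held as its enolate, and it brings in C8 at the aldehyde oxidation level.

**Step 7**
Reactants: 14 (2Z,4S,6E)-4-[(tert-butyldimethylsilyl)oxy]-1-(1,3-dithian-2-yl)-2,6-dimethyl-8-[(triethylsilyl)oxy]octa-2,6-dien-1-one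
Product: 15 (1R,2Z,4S,6E)-4-[(tert-butyldimethylsilyl)oxy]-1-(1,3-dithian-2-yl)-2,6-dimethyl-8-[(triethylsilyl)oxy]octa-2,6-dien-1-ol
Conditions: Me-CBS (0.5 equiv, enantiomer chosen for 15), catecholborane (2 equiv), toluene, −60 → −40 °C; pH 7 buffer
Reagents that add atoms: none
Why: In the Corey–Bakshi–Shibata 1,2-reduction of a 2-acyl-1,3-dithiane the dithianyl group acts as the large substituent, so the appropriate catalyst enantiomer delivers hydride to give the R carbinol at C9.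

**Step 8**
Reactants: 15 (1R,2Z,4S,6E)-4-[(tert-butyldimethylsilyl)oxy]-1-(1,3-dithian-2-yl)-2,6-dimethyl-8-[(triethylsilyl)oxy]octa-2,6-dien-1-ol; 16 angelic acid
Product: 17 (1R,2Z,4S,6E)-4-[(tert-butyldimethylsilyl)oxy]-1-(1,3-dithian-2-yl)-2,6-dimethyl-8-[(triethylsilyl)oxy]octa-2,6-dien-1-yl (2Z)-2-methylbut-2-enoate
Conditions: 16 (3 equiv), 2,4,6-Cl3C6H2COCl (3 equiv), Et3N (6 equiv), toluene, 23 °C, 2 h; then 15, 80 °C
Reagents that add atoms: angelic acid C/C=C(/C)C(=O)O
Why: Yamaguchi mixed-anhydride esterification without a nucleophilic catalyst installs the angelate without isomerisation to the tiglate and with retention at C9.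

**Step 9**
Reactants: 17 (1R,2Z,4S,6E)-4-[(tert-butyldimethylsilyl)oxy]-1-(1,3-dithian-2-yl)-2,6-dimethyl-8-[(triethylsilyl)oxy]octa-2,6-dien-1-yl (2Z)-2-methylbut-2-enoate
Product: 18 (1R,2Z,4S,6E)-4-[(tert-butyldimethylsilyl)oxy]-1-(1,3-dithian-2-yl)-2,6-dimethyl-8-oxoocta-2,6-dien-1-yl (2Z)-2-methylbut-2-enoate
Conditions: (COCl)2 (4 equiv), DMSO (8 equiv), CH2Cl2, −78 → −40 °C; Et3N, → 0 °C
Reagents that add atoms: none
Why: Swern oxidation acts directly on the primary triethylsilyl ether, because the ether oxygen attacks the chlorosulfonium ion with loss of Et3SiCl, while the secondary TBS ether, the dithiane and the ester are inert, so the E-enal forms in one step.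

**Step 10**
Reactants: 18 (1R,2Z,4S,6E)-4-[(tert-butyldimethylsilyl)oxy]-1-(1,3-dithian-2-yl)-2,6-dimethyl-8-oxoocta-2,6-dien-1-yl (2Z)-2-methylbut-2-enoate; 19 vinylmagnesium bromide
Product: 20 (1R,2Z,4S,6E,8S)-4-[(tert-butyldimethylsilyl)oxy]-1-(1,3-dithian-2-yl)-8-hydroxy-2,6-dimethyldeca-2,6,9-trien-1-yl (2Z)-2-methylbut-2-enoate
Conditions: 19 (4 equiv), ZnCl2 (2 equiv), Et2O–dioxane, salts filtered off; (−)-MIB (15 mol %), toluene, −20 °C; aq. NH4Cl
Reagents that add atoms: vinylmagnesium bromide C=C[Mg]Br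
Why: In this amino-alcohol-catalysed asymmetric addition of divinylzinc the (−)-MIB zinc complex transfers vinyl to the Si face of the enal and sets C6 (S here, R in the lactone only through a priority change), and the organozinc leaves the ester and dithiane alone.

**Step 11**
Reactants: 20 (1R,2Z,4S,6E,8S)-4-[(tert-butyldimethylsilyl)oxy]-1-(1,3-dithian-2-yl)-8-hydroxy-2,6-dimethyldeca-2,6,9-trien-1-yl (2Z)-2-methylbut-2-enoate; 21 2-(bromomethyl)acrylic acid
Product: 22 (1R,2Z,4S,6E,8S)-8-{[2-(bromomethyl)acryloyl]oxy}-4-[(tert-butyldimethylsilyl)oxy]-1-(1,3-dithian-2-yl)-2,6-dimethyldeca-2,6,9-trien-1-yl (2Z)-2-methylbut-2-enoate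
Conditions: 21 (1.5 equiv), DCC (1.6 equiv), DMAP (5 mol %), CH2Cl2, −10 °C
Reagents that add atoms: 2-(bromomethyl)acrylic acid C=C(CBr)C(=O)O
Why: Steglich esterification at low temperature with little DMAP acylates the only free hydroxyl with retention at C6 and brings in C11, C12 and C13 with the bromide already in place.

**Step 12**
Reactants: 22 (1R,2Z,4S,6E,8S)-8-{[2-(bromomethyl)acryloyl]oxy}-4-[(tert-butyldimethylsilyl)oxy]-1-(1,3-dithian-2-yl)-2,6-dimethyldeca-2,6,9-trien-1-yl (2Z)-2-methylbut-2-enoate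
Product: 23 (2R,3Z,5S,7E,9S)-9-{[2-(bromomethyl)acryloyl]oxy}-5-[(tert-butyldimethylsilyl)oxy]-3,7-dimethyl-1-oxoundeca-3,7,10-trien-2-yl (2Z)-2-methylbut-2-enoate
Conditions: PhI(OCOCF3)2 (1.5 equiv), MeCN–H2O 9:1, 0 °C, 10 min
Reagents that add atoms: water O
Why: Oxidative dithiane hydrolysis with a hypervalent iodine reagent attacks sulfur within minutes, so the alkenes, the TBS ether, the bromide and the epimerisable C9 survive, and sulfur is gone before the metathesis.

**Step 13**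
Reactants: 23 (2R,3Z,5S,7E,9S)-9-{[2-(bromomethyl)acryloyl]oxy}-5-[(tert-butyldimethylsilyl)oxy]-3,7-dimethyl-1-oxoundeca-3,7,10-trien-2-yl (2Z)-2-methylbut-2-enoate
Product: 24 (2R,3Z,5S,7E)-8-[(2R)-4-(bromomethyl)-5-oxo-2,5-dihydrofuran-2-yl]-5-[(tert-butyldimethylsilyl)oxy]-3,7-dimethyl-1-oxoocta-3,7-dien-2-yl (2Z)-2-methylbut-2-enoate
Conditions: second-generation Hoveyda–Grubbs catalyst (10 mol %), CH2Cl2 (5 mM), 40 °C, argon sparge
Reagents that add atoms: none
Why: In this ring-closing metathesis the catalyst loads on the only monosubstituted alkene and closes onto the acrylate to give the five-membered butenolide, while the trisubstituted alkenes and the aldehyde are spectators and C6 is untouched.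

**Step 14**
Reactants: 24 (2R,3Z,5S,7E)-8-[(2R)-4-(bromomethyl)-5-oxo-2,5-dihydrofuran-2-yl]-5-[(tert-butyldimethylsilyl)oxy]-3,7-dimethyl-1-oxoocta-3,7-dien-2-yl (2Z)-2-methylbut-2-enoate
Product: 26 (1(10)Z,4E,2S,6R,7R,8R,9R)-9-angeloyloxy-2-[(tert-butyldimethylsilyl)oxy]-8-hydroxygermacra-1(10),4,11(13)-trien-12,6-olide, via allylchromium species 25 (not isolated)
Conditions: CrCl2 (12 equiv), THF–DMF 4:1, 23 °C, 24 added by syringe pump over 12 h (final 1 mM); aqueous work-up
Reagents that add atoms: none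
Why: In this intramolecular Nozaki–Hiyama (Barbier-type) allylation two equivalents of CrCl2 convert the bromide into an allylchromium in which the butenolide β-carbon C7, normally an acceptor, becomes the donor (a homoenolate-type d3 synthon) and attacks the electrophilic C8 aldehyde through a chair transition state, anti to the C5 chain on the lactone (C7 R, trans-lactone) and with the ring-locked E-type allyl geometry giving the anti C7/C8 relationship (C8 R), while the allylic transposition unveils the exocyclic methylene.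

**Step 15**
Reactants: 26 (1(10)Z,4E,2S,6R,7R,8R,9R)-9-angeloyloxy-2-[(tert-butyldimethylsilyl)oxy]-8-hydroxygermacra-1(10),4,11(13)-trien-12,6-olide
Product: 27 (1(10)Z,4E,2S,6R,7R,8R,9R)-9-angeloyloxy-2,8-dihydroxygermacra-1(10),4,11(13)-trien-12,6-olide (CNP0311662.1)
Conditions: HF·pyridine, pyridine–THF, 0 → 23 °C
Reagents that add atoms: none
Why: Buffered fluoride desilylation removes the allylic TBS ether without base, so neither conjugate addition to the α-methylene lactone nor angelate migration or isomerisation occurs and no stereocentre is touched.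

**Compound list**
1 | geranyl acetate [(2E)-3,7-dimethylocta-2,6-dien-1-yl acetate] | CC(=O)OC/C=C(\C)CCC=C(C)C | starting material
2 | (2E)-3-methyl-6-oxohex-2-en-1-yl acetate | CC(=O)OC/C=C(\C)CCC=O | intermediate
3 | nitrosobenzene | O=Nc1ccccc1 | starting material
4 | ethyl 2-[bis(2,2,2-trifluoroethoxy)phosphoryl]propanoate | CCOC(=O)C(C)P(=O)(OCC(F)(F)F)OCC(F)(F)F | starting material
5 | (2E,5S)-3-methyl-6-oxo-5-[(phenylamino)oxy]hex-2-en-1-yl acetate | CC(=O)OC/C=C(\C)C[C@H](ONc1ccccc1)C=O | intermediate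
6 | ethyl (2Z,4S,6E)-8-acetoxy-2,6-dimethyl-4-[(phenylamino)oxy]octa-2,6-dienoate | CC(=O)OC/C=C(\C)C[C@H](ONc1ccccc1)/C=C(/C)C(=O)OCC | intermediate
7 | ethyl (2Z,4S,6E)-8-acetoxy-4-hydroxy-2,6-dimethylocta-2,6-dienoate | CC(=O)OC/C=C(\C)C[C@H](O)/C=C(/C)C(=O)OCC | intermediate
8 | (2E)-3-methyl-4-[(2S)-4-methyl-5-oxo-2,5-dihydrofuran-2-yl]but-2-en-1-yl acetate | CC(=O)OC/C=C(\C)C[C@H]1C=C(C)C(=O)O1 | intermediate
9 | N,O-dimethylhydroxylamine hydrochloride | CNOC.Cl | starting material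
10 | (2Z,4S,6E)-4,8-dihydroxy-N-methoxy-N,2,6-trimethylocta-2,6-dienamide | OC/C=C(\C)C[C@H](O)/C=C(/C)C(=O)N(C)OC | intermediate
11 | (2Z,4S,6E)-4-hydroxy-N-methoxy-N,2,6-trimethyl-8-[(triethylsilyl)oxy]octa-2,6-dienamide | CC[Si](CC)(CC)OC/C=C(\C)C[C@H](O)/C=C(/C)C(=O)N(C)OC | intermediate
12 | (2Z,4S,6E)-4-[(tert-butyldimethylsilyl)oxy]-N-methoxy-N,2,6-trimethyl-8-[(triethylsilyl)oxy]octa-2,6-dienamide | CC[Si](CC)(CC)OC/C=C(\C)C[C@H](O[Si](C)(C)C(C)(C)C)/C=C(/C)C(=O)N(C)OC | intermediate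
13 | 1,3-dithiane | C1CSCSC1 | starting material
14 | (2Z,4S,6E)-4-[(tert-butyldimethylsilyl)oxy]-1-(1,3-dithian-2-yl)-2,6-dimethyl-8-[(triethylsilyl)oxy]octa-2,6-dien-1-one | CC[Si](CC)(CC)OC/C=C(\C)C[C@H](O[Si](C)(C)C(C)(C)C)/C=C(/C)C(=O)C1SCCCS1 | intermediate
15 | (1R,2Z,4S,6E)-4-[(tert-butyldimethylsilyl)oxy]-1-(1,3-dithian-2-yl)-2,6-dimethyl-8-[(triethylsilyl)oxy]octa-2,6-dien-1-ol | CC[Si](CC)(CC)OC/C=C(\C)C[C@H](O[Si](C)(C)C(C)(C)C)/C=C(/C)[C@@H](O)C1SCCCS1 | intermediate
16 | angelic acid [(2Z)-2-methylbut-2-enoic acid] | C/C=C(/C)C(=O)O | starting material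
17 | (1R,2Z,4S,6E)-4-[(tert-butyldimethylsilyl)oxy]-1-(1,3-dithian-2-yl)-2,6-dimethyl-8-[(triethylsilyl)oxy]octa-2,6-dien-1-yl (2Z)-2-methylbut-2-enoate | CC[Si](CC)(CC)OC/C=C(\C)C[C@H](O[Si](C)(C)C(C)(C)C)/C=C(/C)[C@@H](OC(=O)/C(C)=C\C)C1SCCCS1 | intermediate
18 | (1R,2Z,4S,6E)-4-[(tert-butyldimethylsilyl)oxy]-1-(1,3-dithian-2-yl)-2,6-dimethyl-8-oxoocta-2,6-dien-1-yl (2Z)-2-methylbut-2-enoate | O=C/C=C(\C)C[C@H](O[Si](C)(C)C(C)(C)C)/C=C(/C)[C@@H](OC(=O)/C(C)=C\C)C1SCCCS1 | intermediate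
19 | vinylmagnesium bromide | C=C[Mg]Br | starting material
20 | (1R,2Z,4S,6E,8S)-4-[(tert-butyldimethylsilyl)oxy]-1-(1,3-dithian-2-yl)-8-hydroxy-2,6-dimethyldeca-2,6,9-trien-1-yl (2Z)-2-methylbut-2-enoate | O[C@@H](C=C)/C=C(\C)C[C@H](O[Si](C)(C)C(C)(C)C)/C=C(/C)[C@@H](OC(=O)/C(C)=C\C)C1SCCCS1 | intermediate
21 | 2-(bromomethyl)acrylic acid | C=C(CBr)C(=O)O | starting material
22 | (1R,2Z,4S,6E,8S)-8-{[2-(bromomethyl)acryloyl]oxy}-4-[(tert-butyldimethylsilyl)oxy]-1-(1,3-dithian-2-yl)-2,6-dimethyldeca-2,6,9-trien-1-yl (2Z)-2-methylbut-2-enoate | C=C(CBr)C(=O)O[C@@H](C=C)/C=C(\C)C[C@H](O[Si](C)(C)C(C)(C)C)/C=C(/C)[C@@H](OC(=O)/C(C)=C\C)C1SCCCS1 | intermediate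
23 | (2R,3Z,5S,7E,9S)-9-{[2-(bromomethyl)acryloyl]oxy}-5-[(tert-butyldimethylsilyl)oxy]-3,7-dimethyl-1-oxoundeca-3,7,10-trien-2-yl (2Z)-2-methylbut-2-enoate | C=C(CBr)C(=O)O[C@@H](C=C)/C=C(\C)C[C@H](O[Si](C)(C)C(C)(C)C)/C=C(/C)[C@@H](OC(=O)/C(C)=C\C)C=O | intermediate
24 | (2R,3Z,5S,7E)-8-[(2R)-4-(bromomethyl)-5-oxo-2,5-dihydrofuran-2-yl]-5-[(tert-butyldimethylsilyl)oxy]-3,7-dimethyl-1-oxoocta-3,7-dien-2-yl (2Z)-2-methylbut-2-enoate | O=C1O[C@@H](C=C1CBr)/C=C(\C)C[C@H](O[Si](C)(C)C(C)(C)C)/C=C(/C)[C@@H](OC(=O)/C(C)=C\C)C=O | intermediate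
25 | allylchromium dichloride derived from 24 (CH2Br replaced by CH2CrCl2, all stereocentres as in 24) | O=C1O[C@@H](C=C1C[Cr](Cl)Cl)/C=C(\C)C[C@H](O[Si](C)(C)C(C)(C)C)/C=C(/C)[C@@H](OC(=O)/C(C)=C\C)C=O | intermediate
26 | (1(10)Z,4E,2S,6R,7R,8R,9R)-9-angeloyloxy-2-[(tert-butyldimethylsilyl)oxy]-8-hydroxygermacra-1(10),4,11(13)-trien-12,6-olide | C=C1C(=O)O[C@@H]2/C=C(\C)C[C@H](O[Si](C)(C)C(C)(C)C)/C=C(/C)[C@@H](OC(=O)/C(C)=C\C)[C@H](O)[C@@H]12 | intermediate
27 | (1(10)Z,4E,2S,6R,7R,8R,9R)-9-angeloyloxy-2,8-dihydroxygermacra-1(10),4,11(13)-trien-12,6-olide (CNP0311662.1) | C=C1C(=O)O[C@@H]2/C=C(\C)C[C@H](O)/C=C(/C)[C@@H](OC(=O)/C(C)=C\C)[C@H](O)[C@@H]12 | target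

**Totals**
Total step count: 15. Longest linear sequence: 15 steps from geranyl acetate, because every coupling partner is bought.

**The three steps most likely to fail**

Step 14, the ring closure, is the riskiest step.
- It pays the entropic cost of forming a ten-membered ring.
- The polar Felkin–Anh bias of the α-acyloxy aldehyde opposes the face demanded by the butenolide and the chair. The required C8/C9 syn diol is the anti-Felkin product.
- Excess divalent chromium may slowly strip the α-acyloxy group.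

The fallback sets out from 24 and replaces the reducing metal by boron. Borylation of the allylic bromide with B2pin2 under Pd2(dba)3 catalysis (toluene, 40 °C) gives the allylboronate aldehyde F1. This is a closed-shell d3 donor that needs no reductant and tolerates long reaction times. At 1 mM with Sc(OTf)3 (10 mol %) it closes through a tighter boron-centred chair to the 8-O-pinacolboryl macrocycle F2. Work-up with triethanolamine returns to the route at 26.

Step 7, the CBS reduction, is risky because the dithianyl group and the twisted Z-alkenyl group are both bulky, so facial discrimination may be poor. The fallback sets out from 14 and moves stereocontrol from the reduction to the acylation. Luche reduction (NaBH4, CeCl3·7H2O, MeOH, −78 °C) gives 15 together with its 1S epimer alcohol F3. An acylative kinetic resolution then esterifies only the R alcohol. It uses angelic anhydride and a chiral isothiourea catalyst, with the enantiomer chosen to recognise the alkenyl π-face of 15. This comes back to the route at 17 and also replaces step 8. Recovered F3 is re-oxidised (SO3·pyridine, DMSO, Et3N) to 14 and recycled.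

Step 10, the asymmetric vinyl transfer, is risky because the Lewis-basic sulfur and ester groups may erode the enantioselectivity of the zinc catalyst. The fallback sets out from 18 and sets C6 by reduction instead of C–C bond formation. Vinylmagnesium bromide alone (THF, −78 °C) gives 20 mixed with its 8R epimer alcohol F4. MnO2 oxidises the mixture to the cross-conjugated vinyl dienone F5. (R)-Me-CBS with catecholborane, where the trisubstituted alkenyl group is large and vinyl is small, then returns to the route at 20.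

**Further compounds**
F1 | step 14 | (2R,3Z,5S,7E)-5-[(tert-butyldimethylsilyl)oxy]-3,7-dimethyl-1-oxo-8-{(2R)-5-oxo-4-[(4,4,5,5-tetramethyl-1,3,2-dioxaborolan-2-yl)methyl]-2,5-dihydrofuran-2-yl}octa-3,7-dien-2-yl (2Z)-2-methylbut-2-enoate | O=C1O[C@@H](C=C1CB1OC(C)(C)C(C)(C)O1)/C=C(\C)C[C@H](O[Si](C)(C)C(C)(C)C)/C=C(/C)[C@@H](OC(=O)/C(C)=C\C)C=O
F2 | step 14 | 8-O-(4,4,5,5-tetramethyl-1,3,2-dioxaborolan-2-yl) derivative of 26 (2S,6R,7R,8R,9R) | C=C1C(=O)O[C@@H]2/C=C(\C)C[C@H](O[Si](C)(C)C(C)(C)C)/C=C(/C)[C@@H](OC(=O)/C(C)=C\C)[C@H](OB3OC(C)(C)C(C)(C)O3)[C@@H]12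
F3 | step 7 | (1S,2Z,4S,6E)-4-[(tert-butyldimethylsilyl)oxy]-1-(1,3-dithian-2-yl)-2,6-dimethyl-8-[(triethylsilyl)oxy]octa-2,6-dien-1-ol | CC[Si](CC)(CC)OC/C=C(\C)C[C@H](O[Si](C)(C)C(C)(C)C)/C=C(/C)[C@H](O)C1SCCCS1
F4 | step 10 | (1R,2Z,4S,6E,8R)-4-[(tert-butyldimethylsilyl)oxy]-1-(1,3-dithian-2-yl)-8-hydroxy-2,6-dimethyldeca-2,6,9-trien-1-yl (2Z)-2-methylbut-2-enoate | O[C@H](C=C)/C=C(\C)C[C@H](O[Si](C)(C)C(C)(C)C)/C=C(/C)[C@@H](OC(=O)/C(C)=C\C)C1SCCCS1
F5 | step 10 | (1R,2Z,4S,6E)-4-[(tert-butyldimethylsilyl)oxy]-1-(1,3-dithian-2-yl)-2,6-dimethyl-8-oxodeca-2,6,9-trien-1-yl (2Z)-2-methylbut-2-enoate | C=CC(=O)/C=C(\C)C[C@H](O[Si](C)(C)C(C)(C)C)/C=C(/C)[C@@H](OC(=O)/C(C)=C\C)C1SCCCS1
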